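## Retrosynthetic overview

- The target flavonol is traced back to its tetra-O-isopropyl ether (BCl3 removes the isopropyl groups and keeps the two methyl ethers). The C3 hydroxyl comes from epoxidation of C2=C3 of the protected flavone followed by acid opening.
- Ring C is the only ring built: C4–C4a is formed by intramolecular Friedel–Crafts acylation of a (Z)-3-aryl-3-aryloxyacrylic acid. The plan rests on C4a of ring A, which is ortho to O1, ortho to the C5 oxygen and para to the C7 methoxy group, and is the only unsubstituted carbon ortho to the aryl ether oxygen (C8 carries oxygen).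
- O1–C2 is formed before that, by oxa-Michael addition of 2,5-diisopropoxy-3-methoxyphenol to the ring B methyl arylpropiolate, followed by saponification.
- The phenol comes from 5-bromovanillin (Dakin oxidation, double O-isopropylation, bromide-to-hydroxyl exchange). The propiolate comes from methyl 3,5-dihydroxy-4-methoxybenzoate (double O-isopropylation, reduction, oxidation, Corey–Fuchs homologation with a chloroformate quench).
- Ring order: rings A and B are bought as arenes and ring C is closed in the key step.

Key step: step 11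

Remark: the target is achiral. Compounds 14, 15 and 16 are drawn as the Z isomers expected from anti addition, and any E isomer from step 9 is carried on, because it should equilibrate under the acidic conditions of step 11.

## Route

Step 1
Reactants: 1 5-bromovanillin (3-bromo-4-hydroxy-5-methoxybenzaldehyde)
Product: 3 2-bromo-6-methoxybenzene-1,4-diol, via aryl formate 2 (not isolated)
Conditions: H2O2 (30% aq), NaOH, H2O/THF, 0 °C → rt, N2; then aq HCl
Reagents that add atoms: hydrogen peroxide, OO
Why: Dakin oxidation: hydroperoxide adds to the aldehyde, the aryl group para to the phenoxide migrates to oxygen to give formate 2, and this is saponified in the same flask, while the bromide and the methyl ether are inert.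

Step 2
Reactants: 3 2-bromo-6-methoxybenzene-1,4-diol; 4 2-bromopropane
Product: 5 1-bromo-2,5-diisopropoxy-3-methoxybenzene
Conditions: K2CO3, 2-bromopropane (excess), DMF, 65 °C, N2
Reagents that add atoms: 2-bromopropane, CC(C)Br (second equivalent, for the second isopropyl group; the first is reactant 4)
Why: Twofold Williamson ether synthesis, one molecule of 2-bromopropane per phenoxide; excess secondary bromide and heat should compensate for competing elimination and for the hindered oxygen between Br and OMe, and exclusion of air protects the hydroquinone.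

Step 3
Reactants: 5 1-bromo-2,5-diisopropoxy-3-methoxybenzene
Product: 6 2,5-diisopropoxy-3-methoxyphenol
Conditions: Pd2(dba)3 (cat.), tBuXPhos (cat.), KOH, 1,4-dioxane/H2O, 100 °C; then aq HCl
Reagents that add atoms: potassium hydroxide, [K+].[OH-]
Why: Palladium-catalysed hydroxylation of an aryl bromide (Buchwald-type C–O coupling with hydroxide from a zerovalent palladium source); the bulky biaryl phosphine favours C–O reductive elimination on this electron-rich, mono-ortho-substituted bromide, and the ethers are untouched.

Step 4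
Reactants: 7 methyl 3,5-dihydroxy-4-methoxybenzoate; 4 2-bromopropane
Product: 8 methyl 3,5-diisopropoxy-4-methoxybenzoate
Conditions: K2CO3, 2-bromopropane (excess), DMF, 65 °C
Reagents that add atoms: 2-bromopropane, CC(C)Br (second equivalent, for the second isopropyl group; the first is reactant 4)
Why: Twofold Williamson ether synthesis on the two equivalent phenols, one molecule of 2-bromopropane for each; the methyl ester is stable to carbonate in DMF.

Step 5
Reactants: 8 methyl 3,5-diisopropoxy-4-methoxybenzoate
Product: 9 (3,5-diisopropoxy-4-methoxyphenyl)methanol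
Conditions: LiAlH4, THF, 0 °C → rt; then H2O
Reagents that add atoms: none
Why: Hydride reduction of an aryl ester to the benzylic alcohol; aryl ethers are inert to LiAlH4.

Step 6
Reactants: 9 (3,5-diisopropoxy-4-methoxyphenyl)methanol
Product: 10 3,5-diisopropoxy-4-methoxybenzaldehyde
Conditions: MnO2 (activated, excess), CH2Cl2, rt
Reagents that add atoms: none
Why: Selective benzylic oxidation with manganese dioxide, which should stop at the aldehyde.

Step 7
Reactants: 10 3,5-diisopropoxy-4-methoxybenzaldehyde
Product: 11 5-(2,2-dibromovinyl)-1,3-diisopropoxy-2-methoxybenzene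
Conditions: CBr4, PPh3, CH2Cl2, 0 °C
Reagents that add atoms: carbon tetrabromide, BrC(Br)(Br)Br
Why: Corey–Fuchs (Ramirez) dibromo-olefination of an aromatic aldehyde via the dibromomethylene ylide, a Wittig-type reaction.

Step 8
Reactants: 11 5-(2,2-dibromovinyl)-1,3-diisopropoxy-2-methoxybenzene
Product: 13 methyl 3-(3,5-diisopropoxy-4-methoxyphenyl)propiolate, via lithium acetylide 12 (not isolated)
Conditions: n-BuLi (2.1 equiv), THF, −78 °C; then ClCO2Me, −78 → 0 °C
Reagents that add atoms: methyl chloroformate, COC(=O)Cl; n-butyllithium, [Li]CCCC (lithium of 12 only)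
Why: Second stage of the Corey–Fuchs reaction: Br/Li exchange, Fritsch–Buttenberg–Wiechell rearrangement and deprotonation give acetylide 12, which is C-acylated by the chloroformate to the alkynoate.

Step 9
Reactants: 6 2,5-diisopropoxy-3-methoxyphenol; 13 methyl 3-(3,5-diisopropoxy-4-methoxyphenyl)propiolate
Product: 14 methyl (Z)-3-(2,5-diisopropoxy-3-methoxyphenoxy)-3-(3,5-diisopropoxy-4-methoxyphenyl)acrylate
Conditions: Cs2CO3 (cat.), DMF, 70 °C
Reagents that add atoms: none
Why: Base-catalysed oxa-Michael addition of a phenoxide to an arylpropiolate; anti addition of ArO and H places the aryloxy group cis to the ester (Z), which is also the isomer with the ring B aryl group trans to the ester.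

Step 10
Reactants: 14 methyl (Z)-3-(2,5-diisopropoxy-3-methoxyphenoxy)-3-(3,5-diisopropoxy-4-methoxyphenyl)acrylate
Product: 15 (Z)-3-(2,5-diisopropoxy-3-methoxyphenoxy)-3-(3,5-diisopropoxy-4-methoxyphenyl)acrylic acid
Conditions: LiOH·H2O, THF/MeOH/H2O, 40 °C; then 1 M HCl, 0 °C
Reagents that add atoms: lithium hydroxide, [Li+].[OH-]
Why: Saponification of a methyl ester; the vinylogous carbonate is a poor acceptor for hydroxide at C3 at this temperature, and cold brief acidification spares the enol ether.

Step 11
Reactants: 15 (Z)-3-(2,5-diisopropoxy-3-methoxyphenoxy)-3-(3,5-diisopropoxy-4-methoxyphenyl)acrylic acid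
Product: 17 2-(3,5-diisopropoxy-4-methoxyphenyl)-5,8-diisopropoxy-7-methoxy-4H-chromen-4-one, via mixed trifluoroacetic anhydride 16 (not isolated)
Conditions: TFAA (3 equiv), CH2Cl2, 0 °C → rt
Reagents that add atoms: trifluoroacetic anhydride, O=C(OC(=O)C(F)(F)F)C(F)(F)F (trifluoroacetyl group of 16 only; no atoms remain in 17)
Why: TFAA should convert acid 15 into mixed anhydride 16, whose acyl carbon (as the anhydride or the derived vinylogous acylium ion) is attacked by the phenoxy carbon ortho to the ether oxygen, and loss of a proton from the arenium ion restores aromaticity and gives the 4-pyranone of 17, forming C4–C4a. The closest known reaction is the classical intramolecular Friedel–Crafts acylation of β-aryloxycinnamic acids (phenol–arylpropiolate adducts) to flavones. Ring C closes as a six-membered ring in the 6-exo-trig mode at the acyl carbon, with the C=O outside the new ring. No stereocentre is formed. The step needs regioselectivity, which the substrate secures because the attacking carbon is the only unsubstituted position ortho to the ether oxygen within reach of the tether and is activated by O1 (ortho), the C5 isopropoxy group (ortho) and the C7 methoxy group (para), and it needs the Z geometry, which is fed from any E isomer by reversible C-protonation of the enol ether in the trifluoroacetic acid that the reaction releases. No Lewis acid is present, so the four isopropyl ethers should survive.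

Step 12
Reactants: 17 2-(3,5-diisopropoxy-4-methoxyphenyl)-5,8-diisopropoxy-7-methoxy-4H-chromen-4-one
Product: 19 3-hydroxy-2-(3,5-diisopropoxy-4-methoxyphenyl)-5,8-diisopropoxy-7-methoxy-4H-chromen-4-one, via epoxyflavanone 18 (not isolated)
Conditions: DMDO (acetone solution), CH2Cl2, 0 °C → rt; volatiles removed; then p-TsOH·H2O (cat.), CH2Cl2, rt
Reagents that add atoms: dimethyldioxirane, CC1(C)OO1
Why: Neutral epoxidation of the C2=C3 enol ether double bond of a fully O-alkylated flavone by a dioxirane, then acid-catalysed opening of the epoxide at C2 (oxocarbenium stabilised by O1 and the aryl group) and loss of H-3 give the flavonol, so the two stereocentres of racemic 18 are erased.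

Step 13
Reactants: 19 3-hydroxy-2-(3,5-diisopropoxy-4-methoxyphenyl)-5,8-diisopropoxy-7-methoxy-4H-chromen-4-one
Product: 20 3,5,8-trihydroxy-2-(3,5-dihydroxy-4-methoxyphenyl)-7-methoxy-4H-chromen-4-one
Conditions: BCl3 (excess, 1 M in CH2Cl2), CH2Cl2, −78 → 0 °C, Ar; then degassed H2O
Reagents that add atoms: none
Why: Lewis-acid dealkylation of aryl ethers: boron-coordinated isopropyl ethers ionise to a secondary cation and chloride far faster than methyl ethers, so low temperature and short contact should leave the C7 and C4' methoxy groups, and inert work-up protects the oxidation-prone 5,8-dihydroxy ring.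

## Compound list

1 | 5-bromovanillin | COc1cc(C=O)cc(Br)c1O | starting material
2 | 3-bromo-4-hydroxy-5-methoxyphenyl formate | COc1cc(OC=O)cc(Br)c1O | intermediate
3 | 2-bromo-6-methoxybenzene-1,4-diol | COc1cc(O)cc(Br)c1O | intermediate
4 | 2-bromopropane | CC(C)Br | starting material
5 | 1-bromo-2,5-diisopropoxy-3-methoxybenzene | COc1cc(OC(C)C)cc(Br)c1OC(C)C | intermediate
6 | 2,5-diisopropoxy-3-methoxyphenol | COc1cc(OC(C)C)cc(O)c1OC(C)C | intermediate
7 | methyl 3,5-dihydroxy-4-methoxybenzoate | COC(=O)c1cc(O)c(OC)c(O)c1 | starting material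
8 | methyl 3,5-diisopropoxy-4-methoxybenzoate | COC(=O)c1cc(OC(C)C)c(OC)c(OC(C)C)c1 | intermediate
9 | (3,5-diisopropoxy-4-methoxyphenyl)methanol | OCc1cc(OC(C)C)c(OC)c(OC(C)C)c1 | intermediate
10 | 3,5-diisopropoxy-4-methoxybenzaldehyde | O=Cc1cc(OC(C)C)c(OC)c(OC(C)C)c1 | intermediate
11 | 5-(2,2-dibromovinyl)-1,3-diisopropoxy-2-methoxybenzene | BrC(Br)=Cc1cc(OC(C)C)c(OC)c(OC(C)C)c1 | intermediate
12 | lithium (3,5-diisopropoxy-4-methoxyphenyl)acetylide | [Li]C#Cc1cc(OC(C)C)c(OC)c(OC(C)C)c1 | intermediate
13 | methyl 3-(3,5-diisopropoxy-4-methoxyphenyl)propiolate | COC(=O)C#Cc1cc(OC(C)C)c(OC)c(OC(C)C)c1 | intermediate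
14 | methyl (Z)-3-(2,5-diisopropoxy-3-methoxyphenoxy)-3-(3,5-diisopropoxy-4-methoxyphenyl)acrylate | COC(=O)/C=C(\Oc1cc(OC(C)C)cc(OC)c1OC(C)C)c1cc(OC(C)C)c(OC)c(OC(C)C)c1 | intermediate
15 | (Z)-3-(2,5-diisopropoxy-3-methoxyphenoxy)-3-(3,5-diisopropoxy-4-methoxyphenyl)acrylic acid | OC(=O)/C=C(\Oc1cc(OC(C)C)cc(OC)c1OC(C)C)c1cc(OC(C)C)c(OC)c(OC(C)C)c1 | intermediate
16 | (Z)-3-(2,5-diisopropoxy-3-methoxyphenoxy)-3-(3,5-diisopropoxy-4-methoxyphenyl)acrylic trifluoroacetic anhydride | O=C(OC(=O)C(F)(F)F)/C=C(\Oc1cc(OC(C)C)cc(OC)c1OC(C)C)c1cc(OC(C)C)c(OC)c(OC(C)C)c1 | intermediate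
17 | 2-(3,5-diisopropoxy-4-methoxyphenyl)-5,8-diisopropoxy-7-methoxy-4H-chromen-4-one | COc1cc(OC(C)C)c2c(=O)cc(-c3cc(OC(C)C)c(OC)c(OC(C)C)c3)oc2c1OC(C)C | intermediate
18 | 2,3-epoxide of 17, a cis-fused 7a-aryl-1a,7a-dihydro-7H-oxireno[2,3-b]chromen-7-one (racemic, one enantiomer drawn) | COc1cc(OC(C)C)c2c(c1OC(C)C)O[C@@]1(c3cc(OC(C)C)c(OC)c(OC(C)C)c3)O[C@H]1C2=O | intermediate
19 | 3-hydroxy-2-(3,5-diisopropoxy-4-methoxyphenyl)-5,8-diisopropoxy-7-methoxy-4H-chromen-4-one | COc1cc(OC(C)C)c2c(=O)c(O)c(-c3cc(OC(C)C)c(OC)c(OC(C)C)c3)oc2c1OC(C)C | intermediate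
20 | 3,5,8-trihydroxy-2-(3,5-dihydroxy-4-methoxyphenyl)-7-methoxy-4H-chromen-4-one | COc1cc(O)c2c(=O)c(O)c(-c3cc(O)c(OC)c(O)c3)oc2c1O | target

## Count

Total step count: 13.
Longest linear sequence: 10 steps (steps 4, 5, 6, 7, 8, 9, 10, 11, 12, 13, from compound 7 to compound 20).

## Steps most likely to fail

**Step 11 (key ring closure).** The β-oxygen stabilises the acylium ion, so the mixed anhydride may be too weak an electrophile. Intermolecular trifluoroacetylation of the electron-rich rings, or acid-induced loss of an isopropyl group, could then overtake ring closure. The fallback builds ring C by the diketone route, setting out from phenol 6 and ester 8 and coming back at flavone 17. Acetylation of 6 with Ac2O and BF3·OEt2 (0 → 40 °C) should proceed by O-acetylation and Fries-type migration to the only free carbon ortho to the hydroxyl, held as a boron chelate, and give 1-(2-hydroxy-3,6-diisopropoxy-4-methoxyphenyl)ethan-1-one F1. Claisen-type condensation of the dianion of F1 (LiN(SiMe3)2, THF, −78 °C → rt) with ester 8 gives 1-(2-hydroxy-3,6-diisopropoxy-4-methoxyphenyl)-3-(3,5-diisopropoxy-4-methoxyphenyl)propane-1,3-dione F2. Cyclodehydration of F2 (cat. p-TsOH, toluene, 80 °C) gives 17.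

**Step 9 (oxa-Michael addition).** The phenoxide is hindered and electron-rich and the alkynoate is deactivated by its electron-rich aryl group. Addition may be slow, so that retro-addition and base-induced degradation of the ester compete at the temperature needed. The fallback uses a more electrophilic acceptor, setting out from dibromoalkene 11 (with phenol 6) and coming back at acid 15. Acetylide 12 is generated as in step 8 and quenched with DMF (aqueous NH4Cl work-up) to give 3-(3,5-diisopropoxy-4-methoxyphenyl)propiolaldehyde F3. Amine-catalysed addition of 6 (cat. Et3N, CH2Cl2, rt) gives (Z)-3-(2,5-diisopropoxy-3-methoxyphenoxy)-3-(3,5-diisopropoxy-4-methoxyphenyl)acrylaldehyde F4. Pinnick oxidation (NaClO2, NaH2PO4, 2-methyl-2-butene, t-BuOH/H2O) gives 15 directly.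

**Step 12 (C3 hydroxylation).** Oxidation of the two trialkoxyaryl rings by the dioxirane may compete with slow epoxidation of the hindered C2=C3 bond, or the epoxide may open with rearrangement instead of enolisation. The fallback is an anionic hydroxylation, setting out from flavone 17 and coming back at flavonol 19. Deprotonation at C3 with LiN(iPr)2 (THF, −78 °C) gives 3-lithio-2-(3,5-diisopropoxy-4-methoxyphenyl)-5,8-diisopropoxy-7-methoxy-4H-chromen-4-one F5. Trapping with B(OMe)3 gives dimethyl [2-(3,5-diisopropoxy-4-methoxyphenyl)-5,8-diisopropoxy-7-methoxy-4-oxo-4H-chromen-3-yl]boronate F6. Oxidation of the C–B bond (H2O2, AcOH, 0 °C) gives 19.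

## Further compounds

F1 | step 11 | 1-(2-hydroxy-3,6-diisopropoxy-4-methoxyphenyl)ethan-1-one | CC(=O)c1c(O)c(OC(C)C)c(OC)cc1OC(C)C
F2 | step 11 | 1-(2-hydroxy-3,6-diisopropoxy-4-methoxyphenyl)-3-(3,5-diisopropoxy-4-methoxyphenyl)propane-1,3-dione | O=C(CC(=O)c1cc(OC(C)C)c(OC)c(OC(C)C)c1)c1c(O)c(OC(C)C)c(OC)cc1OC(C)C
F3 | step 9 | 3-(3,5-diisopropoxy-4-methoxyphenyl)propiolaldehyde | O=CC#Cc1cc(OC(C)C)c(OC)c(OC(C)C)c1
F4 | step 9 | (Z)-3-(2,5-diisopropoxy-3-methoxyphenoxy)-3-(3,5-diisopropoxy-4-methoxyphenyl)acrylaldehyde | O=C/C=C(\Oc1cc(OC(C)C)cc(OC)c1OC(C)C)c1cc(OC(C)C)c(OC)c(OC(C)C)c1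
F5 | step 12 | 3-lithio-2-(3,5-diisopropoxy-4-methoxyphenyl)-5,8-diisopropoxy-7-methoxy-4H-chromen-4-one | COc1cc(OC(C)C)c2c(=O)c([Li])c(-c3cc(OC(C)C)c(OC)c(OC(C)C)c3)oc2c1OC(C)C
F6 | step 12 | dimethyl [2-(3,5-diisopropoxy-4-methoxyphenyl)-5,8-diisopropoxy-7-methoxy-4-oxo-4H-chromen-3-yl]boronate | COB(OC)c1c(-c2cc(OC(C)C)c(OC)c(OC(C)C)c2)oc2c(OC(C)C)c(OC)cc(OC(C)C)c2c1=O
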